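## The problem

Compound 18 is a cis-fused decalin (a 10βH-eremophilane) with six stereocentres, C3, C4, quaternary C5, C7, C9 and C10; its C8 ketone lies between the isopropenyl-bearing C7 and the angeloyloxy-bearing C9, and a second angelate sits on C3. C5 and C10 fix the cis fusion, and in the chair pair with C14 axial on ring A and the C5–C4 bond axial on ring B the 3α-ester, 4β-methyl, 7β-isopropenyl and 9β-ester are all equatorial, so each peripheral centre is the thermodynamically preferred one once that chair is anchored. Kinetic delivery of hydrogen to an sp2 C3, C7 or C9 would come from the open face at each site (α at C3, away from the axial C14; β at C7 and C9, away from ring A) and would leave the substituent axial, so these centres must be set by equilibration, thermodynamic reduction, inversion, or delivery of carbon instead of hydrogen. The vicinal methyls on C4 and C5 are cis, which a suprafacial endo cycloaddition of a diene with an outward methyl terminus does not give directly. Three groups are fragile: the C7 hydrogen is both α to the ketone and allylic, so acid or base moves the isopropenyl alkene into conjugation; the angelates isomerise to tiglates under nucleophilic acyl-transfer catalysis and do not survive hydride or dissolving metal; and the C9 α-acyloxy ketone is open to reductive cleavage and acyl shift. The feature that allows a short entry is ring B, which carries oxygen on C8 and C9 beside the cis C5-methyl/C10-H pair, the imprint of 2-methoxy-5-methyl-1,4-benzoquinone reacting at its methyl-bearing alkene. The C3 oxygen and C4 methyl of ring A are the imprint of a 2-silyloxydiene with a methyl terminus, so C4–C5 and C1–C10 are Diels–Alder bonds.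

## Retrosynthesis

**C7–C11 (18 to 15 + 16).** The isopropenyl group is removed last, giving the silyl enol ether 15 and 2-bromopropene 16. The neighbouring option, coupling at an sp2 C7 followed by reduction, would form the C7–H bond by protonation from the convex face and risks the axial epimer. Acylating after the alkene is in place would expose the α-isopropenyl ketone to base and heat. The precursor is three carbons and one stereocentre simpler. The forward step must deliver carbon to the β face of C7, keep the C7 hydrogen, and stay neutral.

**Enol ether and esters (15 to 14 to 11 + 12).** Enol ether 15 comes from enone 14 by 1,4-hydrosilylation, which fixes the enolate regiochemistry better than deprotonation next to an acyloxy group could. The two ester C–O bonds are then cut to diol 11 and two molecules of angelic acid 12. Both carbinols of 11 already have the final configuration, so one retentive double esterification suffices, provided the Z alkene of 12 is not isomerised.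

**Enone (11 to 10).** The α-hydroxy enone is the transposition product of the γ-hydroxy enol ether 10. This removes the C6 oxygen of the quinone and places the ketone on C8 without a separate deoxygenation. The forward step needs only dilute acid.

**C3 and C4 (10 to 9 to 8 to 7).** The equatorial 3α-alcohol is traced to ketone 9 by dissolving-metal reduction. This must be done here, while ring B is an enol ether and bears no ester or enone. The 4β-methyl of 9 is traced to the 4α-methyl ketone 8 by equilibration, and 8 to the silyl enol ether 7. That equilibration is only favourable once O9 is β, so the 9β-hydroxyl of 7 is the conformational anchor and must be set first.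

**C9 (7 to 6 to 5 to 4).** The 9β-alcohol is reached by inversion of the 9α-alcohol 5. Hydride is expected to reach C9 of the folded adduct 4 from the convex face and so give 9α. Alcohol 5 has a single hydroxyl, so the Mitsunobu reaction to benzoate 6 has no selectivity problem. The later hydride step that reduces the vinylogous ester carbonyl also removes the benzoate.

**C4–C5 and C1–C10 (4 to 2 + 3).** Both bonds are cut together. This takes the bicyclic enedione 4 back to diene 2 and the commercial quinone 3, the largest simplification of the plan. It sets C5 and C10 and supplies every oxygen of the target. The forward reaction must be site-, regio-, endo- and enantioselective; it delivers C4 with the wrong configuration, which is accepted and corrected through 9.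

**Diene (2 to 1).** Diene 2 is the Z silyl enol ether of pent-1-en-3-one 1, made in one step by cutting the Si–O bond.

## Roads not taken

Alternative 1: ring-rearrangement metathesis. The cut trades the C1–C2 ring alkene and the C11–C12 isopropenyl alkene for a methyl-bearing bridging alkene (C1–C11) across ring B, in a bicycle derived from a masked o-benzoquinone. In the forward key step a ruthenium carbene formed at a side-chain vinyl group opens that bridging alkene and gives A1.
- Merits: the isopropenyl alkene is created by the key step itself, so no late C–C bond formation next to the ketone is needed. C3 and C9 already carry hydroxyls and C8 is masked. In this respect it is better than the chosen plan, which depends on a late palladium coupling.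
- Weak points: A1 is the C7 epimer. Correcting it means enolising an unmasked α-isopropenyl ketone, the operation most likely to move the alkene into conjugation. The ring alkene at C1–C2 must be hydrogenated without touching the more reactive 1,1-disubstituted isopropenyl alkene. The carbene must open a trisubstituted bridging alkene, a slow class of ring opening. The cycloaddition that builds the bicycle has no general catalytic enantiocontrol, and the side chain carrying C3 and C4 must be made with its stereocentres beforehand.
- Comparison: the chosen plan sets against this a catalytic asymmetric key step on a commercial quinone and a C7 centre set without epimerisation.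

Alternative 2: catalytic asymmetric intramolecular Diels–Alder reaction. The cut is at C1–C2 and C5–C10, opening both rings to an achiral trienone. In the forward key step the vinyl ketone adds to the tethered silyloxydiene and gives A2.
- Merits: both rings and the quaternary centre form in one step. C4 is still sp2, so no endo-derived epimer arises. C8 and C9 emerge differentiated as ketal and ketone, and there is no C6 oxygen to remove. In bonds and rings formed per step it is better than the chosen key step.
- Weak points: the diene terminus that becomes C5 is fully substituted, and asymmetric catalysis of such a cycloaddition with a ketone dienophile has thin precedent. The linear precursor, with ketal, enone and a silyloxydiene of defined geometry, costs several steps. C4 is then set by protonating a tetrasubstituted enol ether, which has the same facial problem that the chosen plan solves by equilibration. C7 still has to be functionalised after redox adjustment at C8 and C9.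
- Comparison: the chosen plan sets against this two cycloaddition partners available in zero and one step, and a ring B that arrives with the oxidation pattern needed.

Alternative 3: para-dearomatisation of a cresol. The cut is the C4–C5 bond, opening ring A to a phenol with a tethered epoxide. In the forward key step the para carbon attacks the distal epoxide carbon with inversion and gives A3.
- Merits: the C3 hydroxyl and C4 methyl come stereospecifically from an enantioenriched epoxide, and C5 is set in the same cyclisation. The 3,4,5 triad is therefore obtained without epimerisation or thermodynamic reduction. On ring A this road is better than the chosen one.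
- Weak points: C-alkylation at a substituted para carbon competes with O-alkylation and ortho attack. In A3 C10 is sp2, so the cis fusion needs a later face-selective reduction. C9 carries bromine instead of oxygen, and the two vinylic bromides must be told apart, one for the isopropenyl group and one for a C–O bond.
- Comparison: the chosen plan obtains C5, C10 and the C8/C9 oxygens in the key step. It pays on ring A with one equilibration and one inversion.

Key step: step 2

Remarks on the chemistry (assumptions):
- Eremophilane numbering is used. β is the face of the C5 methyl (C14) and of H10. Intermediates lacking C11–C13 are named as trinoreremophilanes (11,12,13-trinor).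
- The enantiomer of the BINOL complex is chosen to give the absolute configuration drawn for 4.
- Borohydride is assumed to reach C9 of 4 from the convex β face, giving the 9α-alcohol 5.

## Steps

Step 1
Reactants: 1 pent-1-en-3-one
Product: 2 (Z)-3-(triisopropylsilyloxy)penta-1,3-diene
Conditions: i-Pr3SiOTf, Et3N, CH2Cl2, 0 °C to rt
Reagents that add atoms: triisopropylsilyl trifluoromethanesulfonate, CC(C)[Si](OS(=O)(=O)C(F)(F)F)(C(C)C)C(C)C
Why: Soft enolisation and O-silylation of an ethyl ketone with a silyl triflate and an amine, which favours the Z enol ether (methyl cis to oxygen); the bulky silyl group is chosen so that the diene survives the Lewis acid of step 2.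

Step 2
Reactants: 2 (Z)-3-(triisopropylsilyloxy)penta-1,3-diene; 3 2-methoxy-5-methyl-1,4-benzoquinone
Product: 4 8-methoxy-4α,5β-dimethyl-3-(triisopropylsilyloxy)-10βH-trinoreremophila-2,7-diene-6,9-dione (cis-fused endo adduct)
Conditions: BINOL, TiCl2(OiPr)2 (10 mol %, BINOL enantiomer giving 4), 4 Å MS, CH2Cl2, −30 °C to rt
Reagents that add atoms: none
Why: Concerted, asynchronous Diels–Alder addition of the silyloxydiene to the Lewis-acid-chelated quinone; the closest known reactions are chelation-controlled additions of butadienes to the methyl-bearing alkene of this quinone and (BINOL)TiCl2-catalysed additions of silyloxydienes to methoxyquinones. Ring A closes as a six-membered carbocycle by [4+2] cycloaddition, the C4–C5 and C1–C10 bonds forming suprafacially on both partners. The methoxy-bearing alkene is a vinylogous ester and does not react. Titanium held between the C9 carbonyl and the methoxy oxygen makes C5 the most electrophilic carbon, and it pairs with the CH(CH3) terminus, the nucleophilic β-carbon of the silyl enol ether. C5 and C10 are set cis by suprafacial addition to the ring alkene. C4 is set by the endo transition state with the Z diene (methyl outward), which places C15 trans to C14; this 4α epimer is corrected in step 6. The absolute configuration comes from the BINOL ligand, which shields one face of the chelated quinone. The step needs site-, regio-, endo- and enantioselectivity; the first three are inherent in the substrates and the fourth is controlled by the catalyst.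

Step 3
Reactants: 4 cis-fused endo adduct
Product: 5 9α-hydroxy-8-methoxy-4α,5β-dimethyl-3-(triisopropylsilyloxy)-10βH-trinoreremophila-2,7-dien-6-one
Conditions: NaBH4, CeCl3·7H2O, MeOH, −78 °C
Reagents that add atoms: none
Why: Luche 1,2-reduction; the C9 carbonyl is an enone carbonyl while the C6 carbonyl is a vinylogous ester next to the quaternary C5 and stays. Hydride is expected from the convex β face of the folded cis-fused adduct, on the side of H10 and away from ring A, so the hydroxyl ends α.

Step 4
Reactants: 5 9α-hydroxy vinylogous ester
Product: 6 9β-benzoyloxy-8-methoxy-4α,5β-dimethyl-3-(triisopropylsilyloxy)-10βH-trinoreremophila-2,7-dien-6-one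
Conditions: PPh3, DIAD, PhCO2H, THF, 0 °C to rt
Reagents that add atoms: benzoic acid, O=C(O)c1ccccc1
Why: Mitsunobu esterification, an SN2 displacement with inversion at C9 by benzoate from the open β face. The only hydroxyl is the one to be inverted, and the vinylogous ester disfavours ionisation at C9.

Step 5
Reactants: 6 9β-benzoate
Product: 7 8-methoxy-4α,5β-dimethyl-3-(triisopropylsilyloxy)-10βH-trinoreremophila-2,7-diene-6α,9β-diol
Conditions: LiAlH4, THF, −78 to 0 °C; aq. potassium sodium tartrate (KNaC4H4O6) work-up
Reagents that add atoms: none
Why: Hydride cleaves the benzoate and adds 1,2 to the vinylogous ester carbonyl (first half of a Stork–Danheiser transposition); the silyl enol ether is inert and the neutral work-up keeps the acid-labile methoxy allylic alcohol. The C6 carbinol is drawn α (convex-face delivery); its configuration is of no consequence because C6 loses its oxygen in step 8.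

Step 6
Reactants: 7 silyl enol ether diol
Product: 9 6α,9β-dihydroxy-8-methoxy-4β,5β-dimethyl-10βH-trinoreremophil-7-en-3-one, via 4α-methyl ketone 8 (not isolated)
Conditions: Bu4NF, THF, 0 °C; then NaOMe, MeOH, rt
Reagents that add atoms: none
Why: Fluoride cleaves the silyl enol ether to ketone 8, and methoxide then equilibrates C4 through the enolate (epimerisation α to a ketone). With O9 β, the chair pair with C14 axial on ring B would put O9 and C14 1,3-diaxial. In the other chair pair a 4α-methyl is axial and 1,3-diaxial to C9 while a 4β-methyl is equatorial, so the cis-dimethyl epimer 9 is favoured.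

Step 7
Reactants: 9 4β-methyl ketone
Product: 10 8-methoxy-4β,5β-dimethyl-10βH-trinoreremophil-7-ene-3α,6α,9β-triol
Conditions: Li, NH3(l), THF, EtOH, −78 °C; NH4Cl
Reagents that add atoms: none
Why: Dissolving-metal reduction of a ketone gives the more stable equatorial alcohol, here 3α and trans to the 4β-methyl. A hydride reagent would attack anti to the axial C14 and give the axial 3β-alcohol. The enol ether and the alkoxides are not reduced.

Step 8
Reactants: 10 triol enol ether
Product: 11 3α,9β-dihydroxy-4β,5β-dimethyl-10βH-trinoreremophil-6-en-8-one
Conditions: 1 M HCl, THF, 0 °C
Reagents that add atoms: water, O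
Why: Stork–Danheiser-type 1,3-carbonyl transposition: acid ionises the C6 hydroxyl through the enol ether, water adds at C8 and methanol is lost, leaving the C6–C7 enone. No stereocentre is formed, and the α-ketol tolerates dilute acid.

Step 9
Reactants: 11 3α,9β-dihydroxy-4β,5β-dimethyl-10βH-trinoreremophil-6-en-8-one; 12 angelic acid (two equivalents are consumed; the second is entered on the reagent line)
Product: 14 3α,9β-bis(angeloyloxy)-4β,5β-dimethyl-10βH-trinoreremophil-6-en-8-one, via angelic 2,4,6-trichlorobenzoic anhydride 13 (not isolated)
Conditions: 12 (excess), 2,4,6-trichlorobenzoyl chloride, Et3N, toluene, rt; then 11, toluene, 80 °C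
Reagents that add atoms: angelic acid (second equivalent of 12), C/C=C(/C)C(=O)O
Why: Yamaguchi esterification through the mixed anhydride 13; each of the two equatorial hydroxyls is acylated with retention by one molecule of 13, so two molecules of angelic acid end up in the product. No nucleophilic acyl-transfer catalyst is used, which keeps the Z geometry of the angeloyl group.

Step 10
Reactants: 14 bis-angelate enone
Product: 15 3α,9β-bis(angeloyloxy)-8-(dimethylphenylsilyloxy)-4β,5β-dimethyl-10βH-trinoreremophil-7-ene
Conditions: PhMe2SiH, RhCl(PPh3)3 (2 mol %), benzene, 50 °C
Reagents that add atoms: dimethylphenylsilane, C[SiH](C)c1ccccc1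
Why: Rhodium-catalysed 1,4-hydrosilylation of an enone with a monohydrosilane gives the silyl enol ether regiospecifically between C7 and C8. The trisubstituted, α-branched angelate alkenes are much less reactive than the ring enone.

Step 11
Reactants: 15 silyl enol ether; 16 2-bromopropene
Product: 18 3α,9β-bis(angeloyloxy)-10βH-eremophil-11-en-8-one (7β-isopropenyl; CNP0174755.1), via tributyltin enolate 17 (not isolated)
Conditions: Bu3SnF, PdCl2[P(o-tol)3]2 (5 mol %), toluene, 85 °C, sealed tube
Reagents that add atoms: none
Why: Palladium-catalysed α-alkenylation of a silyl enol ether through its tin enolate (cross-coupling of a tin enolate with an alkenyl bromide): Bu3SnF converts 15 into 17, which transmetalates to the isopropenylpalladium bromide, and reductive elimination forms C7–C11. Palladium binds C7 on the β face, anti to the axial C5–C4 bond, so the isopropenyl group arrives β and the original C7 hydrogen stays α. This equatorial epimer is also the more stable one, and the neutral medium should leave the new alkene out of conjugation.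

## Compound list

1 | pent-1-en-3-one | CCC(=O)C=C | starting material
2 | (Z)-3-(triisopropylsilyloxy)penta-1,3-diene | C=C/C(O[Si](C(C)C)(C(C)C)C(C)C)=C/C | intermediate
3 | 2-methoxy-5-methyl-1,4-benzoquinone | COC1=CC(=O)C(C)=CC1=O | starting material
4 | 8-methoxy-4α,5β-dimethyl-3-(triisopropylsilyloxy)-10βH-trinoreremophila-2,7-diene-6,9-dione | C[C@@H]1C(O[Si](C(C)C)(C(C)C)C(C)C)=CC[C@@H]2C(=O)C(OC)=CC(=O)[C@]12C | intermediate
5 | 9α-hydroxy-8-methoxy-4α,5β-dimethyl-3-(triisopropylsilyloxy)-10βH-trinoreremophila-2,7-dien-6-one | COC1=CC(=O)[C@@]2(C)[C@H](CC=C(O[Si](C(C)C)(C(C)C)C(C)C)[C@H]2C)[C@@H]1O | intermediate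
6 | 9β-benzoyloxy-8-methoxy-4α,5β-dimethyl-3-(triisopropylsilyloxy)-10βH-trinoreremophila-2,7-dien-6-one | COC1=CC(=O)[C@@]2(C)[C@H](CC=C(O[Si](C(C)C)(C(C)C)C(C)C)[C@H]2C)[C@H]1OC(=O)c1ccccc1 | intermediate
7 | 8-methoxy-4α,5β-dimethyl-3-(triisopropylsilyloxy)-10βH-trinoreremophila-2,7-diene-6α,9β-diol | COC1=C[C@H](O)[C@@]2(C)[C@H](CC=C(O[Si](C(C)C)(C(C)C)C(C)C)[C@H]2C)[C@H]1O | intermediate
8 | 6α,9β-dihydroxy-8-methoxy-4α,5β-dimethyl-10βH-trinoreremophil-7-en-3-one | COC1=C[C@H](O)[C@@]2(C)[C@H](CCC(=O)[C@H]2C)[C@H]1O | intermediate (not isolated)
9 | 6α,9β-dihydroxy-8-methoxy-4β,5β-dimethyl-10βH-trinoreremophil-7-en-3-one | COC1=C[C@H](O)[C@@]2(C)[C@H](CCC(=O)[C@@H]2C)[C@H]1O | intermediate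
10 | 8-methoxy-4β,5β-dimethyl-10βH-trinoreremophil-7-ene-3α,6α,9β-triol | COC1=C[C@H](O)[C@@]2(C)[C@H](CC[C@@H](O)[C@@H]2C)[C@H]1O | intermediate
11 | 3α,9β-dihydroxy-4β,5β-dimethyl-10βH-trinoreremophil-6-en-8-one | C1=C[C@@]2(C)[C@H](CC[C@@H](O)[C@@H]2C)[C@@H](O)C1=O | intermediate
12 | angelic acid, (Z)-2-methylbut-2-enoic acid | C/C=C(/C)C(=O)O | starting material
13 | (Z)-2-methylbut-2-enoic 2,4,6-trichlorobenzoic anhydride | C/C=C(/C)C(=O)OC(=O)c1c(Cl)cc(Cl)cc1Cl | intermediate (not isolated)
14 | 3α,9β-bis(angeloyloxy)-4β,5β-dimethyl-10βH-trinoreremophil-6-en-8-one | C1=C[C@@]2(C)[C@H](CC[C@@H](OC(=O)/C(C)=C\C)[C@@H]2C)[C@@H](OC(=O)/C(C)=C\C)C1=O | intermediate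
15 | 3α,9β-bis(angeloyloxy)-8-(dimethylphenylsilyloxy)-4β,5β-dimethyl-10βH-trinoreremophil-7-ene | C[Si](C)(OC1=CC[C@@]2(C)[C@H](CC[C@@H](OC(=O)/C(C)=C\C)[C@@H]2C)[C@H]1OC(=O)/C(C)=C\C)c1ccccc1 | intermediate
16 | 2-bromopropene | CC(Br)=C | starting material
17 | 3α,9β-bis(angeloyloxy)-4β,5β-dimethyl-8-(tributylstannyloxy)-10βH-trinoreremophil-7-ene | CCCC[Sn](CCCC)(CCCC)OC1=CC[C@@]2(C)[C@H](CC[C@@H](OC(=O)/C(C)=C\C)[C@@H]2C)[C@H]1OC(=O)/C(C)=C\C | intermediate (not isolated)
18 | 3α,9β-bis(angeloyloxy)-10βH-eremophil-11-en-8-one (CNP0174755.1) | C=C(C)[C@H]1C[C@@]2(C)[C@H](CC[C@@H](OC(=O)/C(C)=C\C)[C@@H]2C)[C@@H](OC(=O)/C(C)=C\C)C1=O | target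

## Step count and risks

Total: 11 steps. Longest linear sequence: 11 steps, from 1 to 18; the route is fully linear, with 3, 12 and 16 entering as purchased materials.

**Step 2 (key step).** The cycloaddition may be slow, because a bond must form between the methyl-bearing diene terminus and the methyl-bearing quinone carbon. The chiral titanium complex may also give low facial discrimination, or attack the silyl enol ether in a Mukaiyama–Michael sense. Fallback, from 2 and 3 back to 4: run the cycloaddition racemically with SnCl4 in CH2Cl2 at −78 °C, a chelating Lewis acid known to steer this quinone. Then separate the antipodes of the adduct on a chiral stationary phase. One antipode is 4; the other is the mirror-image adduct F1, which is discarded.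

**Step 11.** The C-bound palladium enolate may undergo β-hydride elimination back to the enone, the tin enolate may be protonated, or the angeloyl group on O9 may shift to the enolate oxygen. Fallback, from 14 back to 18 by cross-coupling at sp2 carbon followed by reduction:
- α-Iodination with I2 and pyridine in CH2Cl2 gives the 7-iodo enone F2.
- Coupling of F2 with tributyl(prop-1-en-2-yl)stannane (Stille reaction; Pd2(dba)3, AsPh3, CuI, NMP) gives the cross-conjugated 7-isopropenyl dienone F3.
- Conjugate reduction of F3 with [(Ph3P)CuH]6 in wet benzene, with kinetic α-protonation of the dienolate, gives 18.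

On this path C7 is set by protonation of the dienolate instead of by carbon delivery, so its configuration would have to be checked.

**Step 3.** Hydride delivery to C9 may occur from the α face, anti to the angular methyl, giving the 9β-alcohol directly; the inversion of step 4 would then lead to the wrong epimer. Fallback, from 4 back to 7 without any inversion: the same Luche reduction then gives the 9β-hydroxy vinylogous ester F4. Step 4 is omitted, and LiAlH4 in THF under the conditions of step 5 reduces the C6 carbonyl of F4 to give 7.

**Step 4.** The oxyphosphonium intermediate may eliminate toward C10 instead of undergoing substitution, or the substitution may be slow at a carbon flanked by the ring fusion. Fallback, from 5 back to 7 by an isolated sulfonate and a naked carboxylate: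
- MsCl and Et3N give the 9α-mesylate F5.
- Cesium acetate with 18-crown-6 in toluene displaces it with inversion to the 9β-acetate F6.
- LiAlH4 then cleaves the acetate of F6 and reduces the C6 carbonyl to give 7.

## Further compounds

F1 | step 2 | enantiomer of 4, ent-8-methoxy-4α,5β-dimethyl-3-(triisopropylsilyloxy)-10βH-trinoreremophila-2,7-diene-6,9-dione | C[C@H]1C(O[Si](C(C)C)(C(C)C)C(C)C)=CC[C@H]2C(=O)C(OC)=CC(=O)[C@@]12C
F2 | step 11 | 3α,9β-bis(angeloyloxy)-7-iodo-4β,5β-dimethyl-10βH-trinoreremophil-6-en-8-one | IC1=C[C@@]2(C)[C@H](CC[C@@H](OC(=O)/C(C)=C\C)[C@@H]2C)[C@@H](OC(=O)/C(C)=C\C)C1=O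
F3 | step 11 | 3α,9β-bis(angeloyloxy)-10βH-eremophila-6,11-dien-8-one | C=C(C)C1=C[C@@]2(C)[C@H](CC[C@@H](OC(=O)/C(C)=C\C)[C@@H]2C)[C@@H](OC(=O)/C(C)=C\C)C1=O
F4 | step 3 | 9β-hydroxy-8-methoxy-4α,5β-dimethyl-3-(triisopropylsilyloxy)-10βH-trinoreremophila-2,7-dien-6-one | COC1=CC(=O)[C@@]2(C)[C@H](CC=C(O[Si](C(C)C)(C(C)C)C(C)C)[C@H]2C)[C@H]1O
F5 | step 4 | 9α-methanesulfonyloxy-8-methoxy-4α,5β-dimethyl-3-(triisopropylsilyloxy)-10βH-trinoreremophila-2,7-dien-6-one | COC1=CC(=O)[C@@]2(C)[C@H](CC=C(O[Si](C(C)C)(C(C)C)C(C)C)[C@H]2C)[C@@H]1OS(C)(=O)=O
F6 | step 4 | 9β-acetoxy-8-methoxy-4α,5β-dimethyl-3-(triisopropylsilyloxy)-10βH-trinoreremophila-2,7-dien-6-one | COC1=CC(=O)[C@@]2(C)[C@H](CC=C(O[Si](C(C)C)(C(C)C)C(C)C)[C@H]2C)[C@H]1OC(C)=O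
A1 | alternative 1 | 7-epi-8,8-dimethoxyeremophila-1,11-diene-3,9-diol (cis-fused) | C=C(C)[C@@H]1C[C@]2(C)[C@@H](C)[C@H](O)C=C[C@@H]2[C@@H](O)C1(OC)OC
A2 | alternative 2 | cis-fused 8,8-ethylenedioxy-4,5-dimethyl-3-(triisopropylsilyloxy)octal-3-en-9-one (eremophilane numbering) | CC1=C(O[Si](C(C)C)(C(C)C)C(C)C)CC[C@@H]2C(=O)C3(OCCO3)CC[C@]12C
A3 | alternative 3 | 7,9-dibromo-3-hydroxy-4,5-dimethyl ring-fused cyclohexa-6,9-dien-8-one (eremophilane numbering) | C[C@H]1[C@H](O)CCC2=C(Br)C(=O)C(Br)=C[C@]12C
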